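Late in a run the product is bounded by the 100 % of substrate charged, but the eta flask is to be read at 2.0 min, and the beta run stands at 6.2 % at 80.0 s. Before that reading I must decide whether its solid reagent deserves a change.

the same everywhere: substrate 0.010 M
- eta: solid reagent 0.025 M; the very flask that is asked about, followed so far
- beta: solid reagent 0.013 M; run made earlier
- flask: solid reagent 0.0250 M; time 2.0 min

| run | time / s | product / % |
|---|---|---|
| eta | 10.0 | 0 |
| beta | 20.0 | 0.5 |
| beta | 40.0 | 2.1 |
| beta | 60.0 | 3.9 |
| beta | 80.0 | 6.2 |

(readings scatter by 0.3 percentage points)

- as a solid, counted per litre of solution: solid reagent
- at the start none of the solid reagent is in solution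
- partner is what solid reagent becomes in solution

- maple: doubling the dissolution coefficient of the solid reagent, all else as stated
- ash: doubling the solubility of the solid reagent, all else as stated

* amount of product at 2.0 min, in percent of the substrate charged
* concentration of partner in solution at 30 s, in percent of saturation
* the change that raises the amount of product at 2.0 min, in percent of the substrate charged most ("none" if none brings more than 2 percentage points) (maple / ash / none)
* amount of product at 2.0 min, in percent of the substrate charged, after maple

I read the beta run by taking the logarithm of a ratio of product readings over the logarithm of the ratio of their times. Between 40.0 s and 80.0 s this gives 1.56 for n, the growth exponent, the power of time that product follows between two readings. An exponent of one is a straight line, with product made at a steady rate from the first moment. An exponent of two is a rate that grows in step with time, as when product waits on something still building up, which chemists call an induction period. The earlier pair of beta readings gives 2.07, so the curve starts near two and then bends, though each reading carries a scatter of 0.3 percentage points.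

The curve shows that something builds up, but not what it is: beta is one curve at one solid charge, and the eta reading of 0 % at 10.0 s adds nothing. So I assume that the solid charge leaves the curve as it is. Scaling the beta reading of 6.2 % up to 2.0 min with the later exponent n gives 11.7 %. I keep the charge and spend the next run on that reading, not on maple or ash.

The forecast reckons otherwise: 13.2 %, partner at 68 % of saturation at 30 s, 14.8 % after maple, and ash as the best change, with the ground “I assume dissolution scales with solid loading”.

    substrate ⇌ intermediate B (K = 0.370, k = 0.00107 s⁻¹)
    solid reagent ⇌ partner, rate k2*(cs2 - [partner]) while solid is left; crystals form when [partner] > cs2 (solubility = 9.30 mM, k = 0.00463 s⁻¹)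
    partner + intermediate B → intermediate C (k = 2.43 M⁻¹ s⁻¹)
    intermediate A → product (k = 0.00265 s⁻¹)
    substrate ⇌ intermediate A (K = 20.5, k = 0.0119 s⁻¹)
    intermediate C ⇌ intermediate D (K = 2.80, k = 0.00419 s⁻¹)

The flask gives 12.6 % at 2.0 min against my 11.7 %, with partner at 12.9 % of saturation at 30 s, 12.6 % after maple, and none as the best change. With the solid charge alone moved from the beta value to this flask's, product at the last beta time stays at 6.74 % against 6.74 %. The same n, scaled from the last beta reading to 3.0 min, gives 22.0 %, and the eta flask read at that time stands at 22.1 %.

All runs were computed with made-up constants; scatter was added.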